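## Analysis of the target

Target 11 is a 7,7'-epoxylignan. It has one oxolane ring (O1, C2, C3, C4, C5), identical 4-hydroxy-3,5-dimethoxyphenyl (syringyl) rings on C2 and C5, and hydroxymethyl groups on C3 and C4.

With C2 taken as the first stereocentre written in the SMILES, the configuration is (2S,3R,4R,5R). The two aryl rings are cis to each other across O1 and the two CH2OH groups are trans. It follows that C2/C3 are trans and C4/C5 are cis.

The constitution is symmetric, but the molecule has no symmetry element. The half C2–O1–C5 with its two aryl rings is locally mirror-symmetric. The half C3–C4 with its two CH2OH groups is locally twofold-symmetric. The chirality of the whole arises only from the way these two halves are joined.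

This is the feature the route uses. A 2,5-cis/3,4-trans oxolane with equal aryl groups exists as a single diastereomer, so the relative configuration of all four centres follows from two independent geometric facts.

Both benzylic bonds C2–O1 and C5–O1 stand para to a free phenol. Acid or strong base can open them through a p-quinone methide. That would epimerise the contra-thermodynamic 4,5-cis centre or let a CH2OH group close to a dioxabicyclo[3.3.0]octane. The phenols are also easily oxidised.

The hard parts are these:
- four contiguous stereocentres;
- a 4,5-cis relation that must be set kinetically next to a labile benzylic centre;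
- absolute control in a molecule whose two halves have the same constitution;
- an endgame that has to stay near neutral.

## Retrosynthetic reasoning

**11 to 10.** No skeletal bond is cut. The two CH2OH groups are traced back to two N-acyl sultam groups, and the two phenols to two pivalates. All four acyl groups fall to one hydride reagent, so auxiliary removal, adjustment of oxidation level and deprotection are a single operation. The free p-hydroxybenzyl ether appears only in the last flask.

**10 to 9 plus 8.** The bonds C2–C3 and C4–C5 are cut together. This cut separates the mirror-symmetric half (C2–O1–C5, ylide 9) from the twofold-symmetric half (C3–C4, dipolarophile 8).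
- Each half is stereochemically trivial on its own. The geometry of 9 encodes 2,5-cis and the E geometry of 8 encodes 3,4-trans.
- Because of the two symmetries there is no endo/exo question and no orientation question.
- The forward reaction closes the only ring, forms two C–C bonds and sets four stereocentres. It has to achieve one thing only: the choice of one face of 8.
- Any cut through a C–O bond would hand a benzylic centre to ionisation chemistry.

**9 to 4.** C2 and C5 are reconnected. Ylide 9 is the ring-opened valence isomer of oxirane 4, reached by breaking the oxirane C–C bond after one-electron oxidation. The stereocentres of 4 are erased in this event, so 4 may be racemic and of either relative configuration. The C–C bond of 4 is a temporary tether: it is made only to bring O1 between two benzylic carbons, and it is then cleaved.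

**4 to 3 to 2 to 1.** The oxirane oxygen comes from a peracid and alkene 3. The pivalates come from acylation of bisphenol 2. The C=C bond of 2 is cut into two molecules of aldehyde 1, joined in the forward sense by reductive carbonyl coupling. The identity of the two aryl rings of 11 is thus used to halve the work.

**8 to 5 plus 6 (through 7).** The two C–N bonds are cut. Bis-acid chloride 6 supplies C3, C4 and both future CH2OH carbons with the E geometry in place. Chiral-pool sultam 5, as its sodium salt 7, supplies the only source of absolute configuration and is recovered at the end.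

## Alternatives that were turned down

**Alternative 1:** (the textbook one) The disconnection is the C5–O1 bond.
- Precursor: the twofold-symmetric tetraol A1. It would be built by two auxiliary-controlled aldol additions of a succinate to a protected form of 1, followed by reduction.
- Forward key step: activation of one of the two equivalent benzylic hydroxyl groups of A1 and invertive closure by the other.
- Reasons for turning it down:
  - A leaving group on a carbon attached to a trialkoxyarene ionises instead of being displaced. C5 then falls under thermodynamic control, which favours 4,5-trans, the opposite of what 11 needs.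
  - The primary hydroxyl groups of A1 sit 1,4 to the cation and would close to the bicyclic bis-ether unless they are protected and later released.
  - The four centres are set in several separate operations and the ring closure sets none reliably.
  - The count would run to well over ten steps.

**Alternative 2:** The disconnection is the C3–C4 bond together with both C–O bonds (the biomimetic cut).
- Forward key step: one-electron oxidation of sinapyl alcohol A2, radical dimerisation to the bis(quinone methide) A3, and addition of one molecule of water across its two termini.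
- Reasons for turning it down:
  - In A3 each quinone methide carbon has the CH2OH group of the other half within reach of a five-membered closure. Intramolecular capture should therefore outrun external water and lead to the furofuran A4.
  - Nothing in A2 or A3 can control the absolute configuration.
  - The configuration at C2 and C5 would be left to chance.
  - The route is the shortest on paper but controls none of the things that make 11 hard.

**Alternative 3:** The disconnection is O1–C5 and C2–C3.
- Forward key step: a Lewis-acid-catalysed formal (3+2) cycloaddition of the enantioenriched donor–acceptor cyclopropane A5 with aldehyde A6. The aldehyde oxygen attacks the benzylic carbon with inversion, and the product is the 2,5-cis oxolane A7.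
- Reasons for turning it down:
  - The option is serious because it delivers 2,5-cis, but A5 already holds two stereocentres and needs an asymmetric cyclopropanation sequence of its own.
  - Its electron-rich aryl donor should make the ring-opened zwitterion long-lived, so stereospecificity is at risk.
  - A7 carries one carboxyl group too many at C3. A Krapcho dealkoxycarbonylation would then have to create C3 by protonation in a separate step.
  - The identity of the two halves of 11 goes unused and the step count is roughly doubled.

Key step: step 5

Assumption: the (2R)-sultam is taken to direct the ylide to the Cα-re face of each enoyl unit, as it does with other uncatalysed cycloaddition partners. Should the sense be the opposite, the equally available (2S)-sultam would be used and nothing else would change.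

## Route

Step 1
Reactants: 1 syringaldehyde (two molecules)
Product: 2 (E)-4,4'-(ethene-1,2-diyl)bis(2,6-dimethoxyphenol)
Conditions: TiCl4, Zn dust (excess), THF, 0 °C then reflux, under Ar; aqueous work-up
Reagents that add atoms: none
Why: McMurry coupling: low-valent titanium couples the aromatic aldehyde reductively and deoxygenates it to the stilbene, while the free phenols only bind extra reagent and are released on work-up. The E isomer should prevail, and the alkene geometry is of no consequence because it is erased in step 5.

Step 2
Reactants: 2 (E)-4,4'-(ethene-1,2-diyl)bis(2,6-dimethoxyphenol)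
Product: 3 (E)-ethene-1,2-diylbis(2,6-dimethoxy-4,1-phenylene) bis(2,2-dimethylpropanoate)
Conditions: PivCl, Et3N, DMAP (cat.), CH2Cl2, 0 °C to rt, under N2
Reagents that add atoms: pivaloyl chloride, CC(C)(C)C(=O)Cl
Why: DMAP-catalysed acylation of the two hindered phenols. The pivalate ties up the para oxygen lone pair, so the later oxirane should be about as robust as an unactivated stilbene oxide, the phenol is shielded from the photo-oxidant, and the group falls to the hydride of step 6.

Step 3
Reactants: 3 (E)-ethene-1,2-diylbis(2,6-dimethoxy-4,1-phenylene) bis(2,2-dimethylpropanoate)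
Product: 4 rac-trans-2,3-bis[3,5-dimethoxy-4-(pivaloyloxy)phenyl]oxirane
Conditions: mCPBA, CH2Cl2, 0 °C to rt
Reagents that add atoms: mCPBA (3-chloroperoxybenzoic acid), O=C(OO)c1cccc(Cl)c1
Why: Prilezhaev epoxidation: concerted syn transfer of oxygen to the E alkene gives the racemic trans oxirane, and the acyloxy groups keep its benzylic C–O bonds from ionising under the carboxylic acid that is formed. Both stereocentres are temporary and vanish in step 5.

Step 4
Reactants: 5 (2R)-bornane-10,2-sultam (two molecules), 6 fumaryl chloride
Product: 8 N,N'-fumaroylbis[(2R)-bornane-10,2-sultam], via sodium sultamide 7 (not isolated)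
Conditions: NaH, toluene, 0 °C to rt; then 6 (0.5 equiv), rt
Reagents that add atoms: sodium hydride, [Na+].[H-] (its sodium stands in 7 only)
Why: N-acylation of the sodium salt of the sultam with a bis-acid chloride, with the E geometry retained. The stereocentres come unchanged from the chiral pool, and the product should be a crystalline, twofold-symmetric, very electron-poor alkene.

Step 5
Reactants: 4 rac-trans-2,3-bis[3,5-dimethoxy-4-(pivaloyloxy)phenyl]oxirane, 8 N,N'-fumaroylbis[(2R)-bornane-10,2-sultam]
Product: 10 N,N'-{[(2S,3S,4S,5R)-2,5-bis(3,5-dimethoxy-4-pivaloyloxyphenyl)oxolane-3,4-diyl]dicarbonyl}bis[(2R)-bornane-10,2-sultam], via carbonyl ylide 9 (not isolated)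
Conditions: 4-mesityl-2,6-diphenylpyrylium tetrafluoroborate (cat.), blue LEDs (ca. 450 nm), 4 Å MS, degassed CH2Cl2, 0 °C
Reagents that add atoms: none
Why: Proposed new method: the excited pyrylium salt removes one electron from an arene of 4, the strained oxirane C–C bond of the radical cation breaks, and return of the electron from the pyranyl radical gives the neutral carbonyl ylide 9, which settles in its W-shaped form with both aryl groups exo whichever isomer of 4 is used. The closest known reaction types are the photoinduced-electron-transfer (3+2) cycloaddition of 2,3-diaryloxiranes with fumaric diesters, which gives racemic 2,5-cis-diaryloxolane-3,4-dicarboxylates, and the uncatalysed, highly face-selective cycloadditions of dienes to 8 and of 1,3-dipoles to N-enoyl bornane-10,2-sultams; only their union is new. The oxolane ring closes in a concerted suprafacial 4π+2π mode in which C2–C3 and C4–C5 form together, under HOMO(ylide)–LUMO(alkene) control, for which the very electron-poor 8 is the matched partner. C2 and C5 become cis because both aryl groups stand exo on 9. C3 and C4 become trans because the E geometry of 8 is transferred suprafacially. Since 9 has a mirror plane and 8 a twofold axis, endo and exo approach and both orientations coincide, so that each face of 8 can give one adduct only, the one with the 2,3-trans-3,4-trans-4,5-cis pattern. The absolute configuration is controlled by the two (2R)-sultam units, which in their s-cis, C=O/SO2-anti conformation shield the same side of the alkene and leave the Cα-re/Cα'-re face open, attack on which gives (3S,4S) and with it (2S,5R). The only selectivity that is needed is therefore facial, and chemoselective oxidation of 4 rather than 8 is secured by the electron-rich arenes of 4 and the electron-poor π system of 8.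

Step 6
Reactants: 10 N,N'-{[(2S,3S,4S,5R)-2,5-bis(3,5-dimethoxy-4-pivaloyloxyphenyl)oxolane-3,4-diyl]dicarbonyl}bis[(2R)-bornane-10,2-sultam]
Product: 11 4,4'-[(2S,3R,4R,5R)-3,4-bis(hydroxymethyl)oxolane-2,5-diyl]bis(2,6-dimethoxyphenol) (target)
Conditions: LiAlH4 (excess), THF, 0 °C to rt; aqueous work-up at about pH 7
Reagents that add atoms: none
Why: Hydride reduction of N-acyl sultams to primary alcohols with release of the auxiliary is standard, and aryl pivalates are cleaved by the same reagent, so all four acyl groups should fall in one operation. No stereocentre is touched (the descriptors at C3 and C4 change from S to R only because the CIP priorities change), and the near-neutral work-up avoids quinone methide epimerisation at C2 and C5.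

## Compound list

1 | syringaldehyde (4-hydroxy-3,5-dimethoxybenzaldehyde) | COc1cc(C=O)cc(OC)c1O | starting material
2 | (E)-4,4'-(ethene-1,2-diyl)bis(2,6-dimethoxyphenol) | COc1cc(/C=C/c2cc(OC)c(O)c(OC)c2)cc(OC)c1O | intermediate
3 | (E)-ethene-1,2-diylbis(2,6-dimethoxy-4,1-phenylene) bis(2,2-dimethylpropanoate) | COc1cc(/C=C/c2cc(OC)c(OC(=O)C(C)(C)C)c(OC)c2)cc(OC)c1OC(=O)C(C)(C)C | intermediate
4 | rac-trans-2,3-bis[3,5-dimethoxy-4-(pivaloyloxy)phenyl]oxirane (racemate, the (2R,3R) enantiomer drawn) | COc1cc([C@@H]2[C@H](O2)c2cc(OC)c(OC(=O)C(C)(C)C)c(OC)c2)cc(OC)c1OC(=O)C(C)(C)C | intermediate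
5 | (2R)-bornane-10,2-sultam, (1S,2R,4R) | N1[C@@H]2C[C@H]3CC[C@]2(CS1(=O)=O)C3(C)C | starting material
6 | fumaryl chloride | O=C(Cl)/C=C/C(=O)Cl | starting material
7 | sodium salt of (2R)-bornane-10,2-sultam | [Na+].[N-]1[C@@H]2C[C@H]3CC[C@]2(CS1(=O)=O)C3(C)C | intermediate (not isolated)
8 | N,N'-fumaroylbis[(2R)-bornane-10,2-sultam] | O=C(/C=C/C(=O)N1[C@@H]2C[C@H]3CC[C@]2(CS1(=O)=O)C3(C)C)N1[C@@H]2C[C@H]3CC[C@]2(CS1(=O)=O)C3(C)C | intermediate
9 | W-shaped (exo,exo) carbonyl ylide, bis[3,5-dimethoxy-4-(pivaloyloxy)benzylidene]oxonium ylide | COc1cc(/C=[O+]/[CH-]c2cc(OC)c(OC(=O)C(C)(C)C)c(OC)c2)cc(OC)c1OC(=O)C(C)(C)C | intermediate (not isolated)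
10 | N,N'-{[(2S,3S,4S,5R)-2,5-bis(3,5-dimethoxy-4-pivaloyloxyphenyl)oxolane-3,4-diyl]dicarbonyl}bis[(2R)-bornane-10,2-sultam] | COc1cc([C@H]2O[C@@H](c3cc(OC)c(OC(=O)C(C)(C)C)c(OC)c3)[C@@H](C(=O)N4[C@@H]5C[C@H]6CC[C@]5(CS4(=O)=O)C6(C)C)[C@@H]2C(=O)N7[C@@H]8C[C@H]9CC[C@]8(CS7(=O)=O)C9(C)C)cc(OC)c1OC(=O)C(C)(C)C | intermediate
11 | 4,4'-[(2S,3R,4R,5R)-3,4-bis(hydroxymethyl)oxolane-2,5-diyl]bis(2,6-dimethoxyphenol) | COc1cc([C@H]2O[C@@H](c3cc(OC)c(O)c(OC)c3)[C@@H](CO)[C@@H]2CO)cc(OC)c1O | target

## Step count and least certain steps

Total step count: 6.
Longest linear sequence: 5 (steps 1, 2, 3, 5 and 6). Step 4 is the convergent branch.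

**Step 5 (key step, proposed new method).** Three processes are most likely to hurt.
- Unproductive back electron transfer before the C–C bond breaks. The hole rests on a dimethoxy-acyloxy arene with little density at the benzylic carbon, and a 1,2-shift of the radical cation to carbonyl isomers can compete.
- Slow capture of the ylide. One bulky acyl sultam has to pass under an aryl group (the future 4,5-cis relation), so re-closure or fragmentation of the ylide may win.
- Erosion of facial selectivity, because the reaction is not run at cryogenic temperature.

The fallback uses known chemistry and replaces induction by resolution.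
- It sets out from 4, which is irradiated under the same conditions with commercial dibenzyl fumarate. This reaction type is known for fumaric diesters and gives the racemic dibenzyl oxolane-3,4-dicarboxylate F1.
- Hydrogenolysis (H2, Pd/C, EtOAc) gives the racemic oxolane-3,4-dicarboxylic acid F2.
- Oxalyl chloride with catalytic DMF gives the racemic bis(acid chloride) F3.
- Acylation of 7 with F3 gives 10 together with its (2R,3R,4R,5S) diastereomer F4.
- The two are separated by crystallisation or chromatography, and the route is rejoined at 10.

**Step 6.** Four things may go wrong: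
- incomplete reduction of the hindered acyl sultam that is cis to the C5 aryl group;
- enolisation and epimerisation at C3 or C4 by the basic hydride;
- opening of a benzylic C–O bond assisted by the aluminium phenoxide once the pivalates have fallen, through a quinone methide, with loss of configuration at C2 or C5 or reductive ring cleavage;
- poor recovery of the polar product from aluminium salts.

The fallback separates cleavage from reduction. It sets out from 10. Hydrolysis with LiOH in aqueous THF removes both auxiliaries and both pivalates and gives the (2S,3S,4S,5R)-bis(4-hydroxy-3,5-dimethoxyphenyl)oxolane-3,4-dicarboxylic acid F8. The electrophilic hydride BH3·THF then reduces only the carboxyl groups, and methanolysis of the borates returns the route at 11.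

**Step 1.** The titanium phenoxide makes the aldehyde less electrophilic, so the coupling may stall before deoxygenation. The electron-rich bisphenol may also be oxidised by air during isolation.

The fallback builds the alkene by metathesis. It sets out from 1.
- Acylation with PivCl, Et3N and DMAP gives 4-formyl-2,6-dimethoxyphenyl pivalate F5.
- Wittig methylenation (Ph3P=CH2, THF, 0 °C) gives 4-ethenyl-2,6-dimethoxyphenyl pivalate F6.
- Homometathesis with the second-generation Grubbs catalyst RuCl2(=CHPh)(PCy3)(H2IMes) in CH2Cl2 at reflux gives the E stilbene, and the route is rejoined at 3.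

**Step 3.** Oxygen transfer to the electronically deactivated stilbene may be slow. Long exposure to peracid and carboxylic acid may then lead to opening or rearrangement of the oxirane.

The fallback replaces direct oxygen transfer by halohydrin formation and ring closure. It sets out from 3. NBS in aqueous THF gives the racemic erythro bromohydrin F7 by anti addition. K2CO3 in dry acetone closes it with inversion, and the route is rejoined at 4.

## Further compounds

F1 | step 5 | rac-dibenzyl (2S*,3S*,4S*,5R*)-2,5-bis[3,5-dimethoxy-4-(pivaloyloxy)phenyl]oxolane-3,4-dicarboxylate (racemate, one enantiomer drawn) | COc1cc([C@H]2O[C@@H](c3cc(OC)c(OC(=O)C(C)(C)C)c(OC)c3)[C@@H](C(=O)OCc3ccccc3)[C@@H]2C(=O)OCc2ccccc2)cc(OC)c1OC(=O)C(C)(C)C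
F2 | step 5 | rac-(2S*,3S*,4S*,5R*)-2,5-bis[3,5-dimethoxy-4-(pivaloyloxy)phenyl]oxolane-3,4-dicarboxylic acid (racemate, one enantiomer drawn) | COc1cc([C@H]2O[C@@H](c3cc(OC)c(OC(=O)C(C)(C)C)c(OC)c3)[C@@H](C(=O)O)[C@@H]2C(=O)O)cc(OC)c1OC(=O)C(C)(C)C
F3 | step 5 | rac-(2S*,3S*,4S*,5R*)-2,5-bis[3,5-dimethoxy-4-(pivaloyloxy)phenyl]oxolane-3,4-dicarbonyl dichloride (racemate, one enantiomer drawn) | COc1cc([C@H]2O[C@@H](c3cc(OC)c(OC(=O)C(C)(C)C)c(OC)c3)[C@@H](C(=O)Cl)[C@@H]2C(=O)Cl)cc(OC)c1OC(=O)C(C)(C)C
F4 | step 5 | N,N'-{[(2R,3R,4R,5S)-2,5-bis(3,5-dimethoxy-4-pivaloyloxyphenyl)oxolane-3,4-diyl]dicarbonyl}bis[(2R)-bornane-10,2-sultam] (diastereomer of 10) | COc1cc([C@@H]2O[C@H](c3cc(OC)c(OC(=O)C(C)(C)C)c(OC)c3)[C@H](C(=O)N4[C@@H]5C[C@H]6CC[C@]5(CS4(=O)=O)C6(C)C)[C@H]2C(=O)N7[C@@H]8C[C@H]9CC[C@]8(CS7(=O)=O)C9(C)C)cc(OC)c1OC(=O)C(C)(C)C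
F5 | step 1 | 4-formyl-2,6-dimethoxyphenyl 2,2-dimethylpropanoate | COc1cc(C=O)cc(OC)c1OC(=O)C(C)(C)C
F6 | step 1 | 4-ethenyl-2,6-dimethoxyphenyl 2,2-dimethylpropanoate | C=Cc1cc(OC)c(OC(=O)C(C)(C)C)c(OC)c1
F7 | step 3 | rac-(1R*,2S*)-2-bromo-1,2-bis[3,5-dimethoxy-4-(pivaloyloxy)phenyl]ethanol (racemate, one enantiomer drawn) | COc1cc([C@@H](O)[C@@H](Br)c2cc(OC)c(OC(=O)C(C)(C)C)c(OC)c2)cc(OC)c1OC(=O)C(C)(C)C
F8 | step 6 | (2S,3S,4S,5R)-2,5-bis(4-hydroxy-3,5-dimethoxyphenyl)oxolane-3,4-dicarboxylic acid | COc1cc([C@H]2O[C@@H](c3cc(OC)c(O)c(OC)c3)[C@@H](C(=O)O)[C@@H]2C(=O)O)cc(OC)c1O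
A1 | alternative 1 | (1S,2R,3R,4S)-1,4-bis[4-(benzyloxy)-3,5-dimethoxyphenyl]-2,3-bis(hydroxymethyl)butane-1,4-diol | COc1cc([C@@H](O)[C@@H](CO)[C@H](CO)[C@H](O)c2cc(OC)c(OCc3ccccc3)c(OC)c2)cc(OC)c1OCc1ccccc1
A2 | alternative 2 | sinapyl alcohol | COc1cc(/C=C/CO)cc(OC)c1O
A3 | alternative 2 | rac-4,4'-[(2R*,3R*)-2,3-bis(hydroxymethyl)butane-1,4-diylidene]bis(2,6-dimethoxycyclohexa-2,5-dien-1-one) (racemate, one enantiomer drawn) | COC1=CC(=C[C@@H](CO)[C@H](CO)C=C2C=C(OC)C(=O)C(OC)=C2)C=C(OC)C1=O
A4 | alternative 2 | rac-syringaresinol (racemate, one enantiomer drawn) | COc1cc(cc(OC)c1O)[C@@H]1[C@H]2CO[C@@H]([C@H]2CO1)c1cc(OC)c(O)c(OC)c1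
A5 | alternative 3 | dimethyl (2S,3R)-2-[4-(benzyloxy)-3,5-dimethoxyphenyl]-3-[(benzyloxy)methyl]cyclopropane-1,1-dicarboxylate | COC(=O)C1(C(=O)OC)[C@H](c2cc(OC)c(OCc3ccccc3)c(OC)c2)[C@H]1COCc1ccccc1
A6 | alternative 3 | 4-(benzyloxy)-3,5-dimethoxybenzaldehyde | COc1cc(C=O)cc(OC)c1OCc1ccccc1
A7 | alternative 3 | dimethyl (2R,4R,5R)-2,5-bis[4-(benzyloxy)-3,5-dimethoxyphenyl]-4-[(benzyloxy)methyl]oxolane-3,3-dicarboxylate | COc1cc([C@H]2O[C@@H](c3cc(OC)c(OCc4ccccc4)c(OC)c3)[C@@H](COCc3ccccc3)C2(C(=O)OC)C(=O)OC)cc(OC)c1OCc1ccccc1
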